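**Retrosynthetic overview**

1. Feature: in the carbocycle C5–C9, C6 (OH, CO2Me) is the central carbon of a hydroxymalonate whose second ester carbon has become C7. C7(OMe)=C8(OMe)–C9(=O) is the methyl enol ether of a 2-methoxycyclopentane-1,3-dione, spiro-joined at C5 to the 3(2H)-furanone ring O1–C5.
2. Target 15 ⇐ desilylation and methylation of the C7 enol oxygen ⇐ spiro dione 13 ⇐ C7–C8 bond by Dieckmann closure onto one of two diastereotopic malonate esters ⇐ furanone 12, which carries the methoxyacetyl group (C9, C8) and the silyloxymalonate (C6, C7) on C5.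
3. 12 ⇐ C5–C6 bond by Mukaiyama aldol of the 3-silyloxyfuran 9 with dimethyl oxomalonate 10. This is done racemically and resolved, because C5 is the only stereocentre of 12 and resolution keeps the uncertainty of the route in the ring closure.
4. 9 ⇐ C5–C9 bond by C-acylation of the 5-aryl-3(2H)-furanone 6 with methoxyacetyl chloride ⇐ cyclodehydration of a 4-hydroxy-1,3-diketone made from 4'-hydroxyacetophenone and benzyloxyacetyl chloride.
5. Ring order: furanone ring (step 3), then cyclopentenedione ring (step 8).

Key step: step 8

Remark: locants O1 to C9 are those of the 1-oxaspiro[4.4]nonane skeleton of 15 and are used for the corresponding atoms of every intermediate; dione 13 will be a mixture of enol tautomers and is drawn as its C7 enol.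

**Route**

Step 1
Reactants: 1 1-(4-hydroxyphenyl)ethan-1-one
Product: 2 1-{4-[tri(propan-2-yl)silyloxy]phenyl}ethan-1-one
Conditions: TIPSCl, imidazole, DMF, rt
Reagents that add atoms: chlorotri(propan-2-yl)silane, CC(C)[Si](Cl)(C(C)C)C(C)C
Why: Imidazole-promoted O-silylation of a phenol is routine and masks the only acidic OH before the enolate chemistry; no stereocentre is involved.

Step 2
Reactants: 2 1-{4-[tri(propan-2-yl)silyloxy]phenyl}ethan-1-one; 3 (benzyloxy)acetyl chloride
Product: 4 4-(benzyloxy)-1-{4-[tri(propan-2-yl)silyloxy]phenyl}butane-1,3-dione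
Conditions: LiHMDS (2.1 equiv), THF, −78 °C; then 3, −78 → 0 °C; aq. NH4Cl
Reagents that add atoms: none
Why: C-acylation of the lithium enolate of an aryl methyl ketone by an acid chloride (crossed Claisen-type acylation) should stop at the 1,3-diketone because the second equivalent of base holds the product as its unreactive lithium diketonate.

Step 3
Reactants: 4 4-(benzyloxy)-1-{4-[tri(propan-2-yl)silyloxy]phenyl}butane-1,3-dione
Product: 6 5-{4-[tri(propan-2-yl)silyloxy]phenyl}furan-3(2H)-one, via hydroxy diketone 5 (not isolated)
Conditions: H2 (1 atm), 10% Pd/C, EtOAc, rt; filter; TsOH·H2O (5 mol %), CH2Cl2, rt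
Reagents that add atoms: none
Why: Hydrogenolysis of the benzyl ether frees the primary alcohol, which under acid catalysis adds 5-exo-trig to the aryl ketone and loses water to give the vinylogous ester, the classical cyclodehydration of a 4-hydroxy-1,3-diketone to a 3(2H)-furanone.

Step 4
Reactants: 6 5-{4-[tri(propan-2-yl)silyloxy]phenyl}furan-3(2H)-one; 7 methoxyacetyl chloride
Product: 8 1-(3-hydroxy-5-{4-[tri(propan-2-yl)silyloxy]phenyl}furan-2-yl)-2-methoxyethan-1-one
Conditions: LiHMDS (2.2 equiv), THF, −78 °C; then 7 (1.05 equiv), −78 → 0 °C; 1 M HCl work-up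
Reagents that add atoms: none
Why: Deprotonation is possible only at C5 (the furanone CH2, giving an aromatic 3-furanolate), and Claisen-type C-acylation with the acid chloride should give the 2-acyl-3-hydroxyfuran, whose acidic chelated enol is held as its lithium salt by the second equivalent of base while any O-acylated furan passes its acyl group on to unreacted enolate.

Step 5
Reactants: 8 1-(3-hydroxy-5-{4-[tri(propan-2-yl)silyloxy]phenyl}furan-2-yl)-2-methoxyethan-1-one
Product: 9 2-methoxy-1-(3-(triethylsilyloxy)-5-{4-[tri(propan-2-yl)silyloxy]phenyl}furan-2-yl)ethan-1-one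
Conditions: TESCl (1.2 equiv), Et3N (1.5 equiv), CH2Cl2, 0 °C; filtered through Celite under argon, used crude
Reagents that add atoms: chlorotriethylsilane, CC[Si](Cl)(CC)CC
Why: O-silylation of the acidic enol OH with a silyl chloride and an amine gives the silyl enol ether of the β-diketone, which removes the stabilising hydrogen bond and makes C5 a Mukaiyama donor.

Step 6
Reactants: 9 2-methoxy-1-(3-(triethylsilyloxy)-5-{4-[tri(propan-2-yl)silyloxy]phenyl}furan-2-yl)ethan-1-one; 10 dimethyl 2-oxopropanedioate
Product: 11 rac-dimethyl 2-[2-(methoxyacetyl)-3-oxo-5-{4-[tri(propan-2-yl)silyloxy]phenyl}-2,3-dihydrofuran-2-yl]-2-(triethylsilyloxy)propanedioate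
Conditions: 10 (1.5 equiv, freshly distilled), TESOTf (10 mol %), CH2Cl2, −78 → −40 °C; Et3N quench
Reagents that add atoms: none
Why: In this Mukaiyama aldol addition under silyl triflate catalysis the silyl-activated keto group of 10 should be attacked by C5 of the 3-silyloxyfuran, the position that gives a cation stabilised by both the silyloxy group and O1, and silyl transfer to the next molecule of 10 leaves the new tertiary oxygen as its triethylsilyl ether so that no retro-aldol can follow; C5 is formed without control, as the racemate.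

Step 7
Reactants: 11 rac-dimethyl 2-[2-(methoxyacetyl)-3-oxo-5-{4-[tri(propan-2-yl)silyloxy]phenyl}-2,3-dihydrofuran-2-yl]-2-(triethylsilyloxy)propanedioate
Product: 12 dimethyl 2-[(2S)-2-(methoxyacetyl)-3-oxo-5-{4-[tri(propan-2-yl)silyloxy]phenyl}-2,3-dihydrofuran-2-yl]-2-(triethylsilyloxy)propanedioate
Conditions: preparative SFC, immobilised amylose tris(3,5-dimethylphenylcarbamate) phase, CO2/i-PrOH
Reagents that add atoms: none
Why: Resolution by preparative chromatography on a chiral stationary phase is dependable for a neutral UV-active compound whose quaternary C5 cannot epimerise while the C6 oxygen is silylated; which fraction is the (S)-enantiomer would be settled by anomalous-dispersion X-ray analysis or by the sign of rotation of 15.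

Step 8
Reactants: 12 dimethyl 2-[(2S)-2-(methoxyacetyl)-3-oxo-5-{4-[tri(propan-2-yl)silyloxy]phenyl}-2,3-dihydrofuran-2-yl]-2-(triethylsilyloxy)propanedioate
Product: 13 methyl (5S,6R)-7-hydroxy-8-methoxy-4,9-dioxo-6-(triethylsilyloxy)-2-{4-[tri(propan-2-yl)silyloxy]phenyl}-1-oxaspiro[4.4]nona-2,7-diene-6-carboxylate
Conditions: LiHMDS (2.5 equiv), THF, −78 °C, 30 min; then −78 → 0 °C; AcOH in THF at −78 °C, brine
Reagents that add atoms: none
Why: LiHMDS removes a proton from C8, the only enolisable carbon of 12, the enolate carbon adds to one of the two ester carbonyls on C6, methoxide leaves, and the 2-methoxy-1,3-dione is deprotonated at once by the second equivalent of base, so that the closure cannot reverse and the product is shielded as its enolate. The closest known reaction type is the Dieckmann (intramolecular Claisen) condensation of 4-oxo esters to 2-substituted cyclopentane-1,3-diones, run here with substrate-controlled choice between two diastereotopic ester groups. The carbocycle C5–C6–C7–C8–C9 closes 5-exo-trig at the ester carbonyl with the enolate double bond C8=C9 inside the new ring, the mode of the 4-oxo ester closures, and is helped by the two fully substituted carbons C5 and C6. C6 becomes a stereocentre under control of C5: addition to either ester is reversible, the two adducts exchange through the open enolate, and the one expected to go on is that in which the triethylsilyloxy group sits on the ring face of the small ring oxygen O1 and the spectator ester lies beside the C4 carbonyl, where lithium can bridge the two carbonyl oxygens, which gives (5S,6R). The step needs site selectivity (only C8 can be deprotonated, and complete enolisation at −78 °C before warming keeps liberated methoxide away from the C9 carbonyl), survival of the C5–C6 bond (the silyl ether on the C6 oxygen rules out retro-aldol loss of the oxomalonate) and the choice between the two esters (secured by the C5 stereocentre as described).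

Step 9
Reactants: 13 methyl (5S,6R)-7-hydroxy-8-methoxy-4,9-dioxo-6-(triethylsilyloxy)-2-{4-[tri(propan-2-yl)silyloxy]phenyl}-1-oxaspiro[4.4]nona-2,7-diene-6-carboxylate
Product: 14 methyl (5S,6R)-7,8-dimethoxy-4,9-dioxo-6-(triethylsilyloxy)-2-{4-[tri(propan-2-yl)silyloxy]phenyl}-1-oxaspiro[4.4]nona-2,7-diene-6-carboxylate
Conditions: TMSCHN2 (1.5 equiv), toluene/MeOH (4:1), 0 °C
Reagents that add atoms: (trimethylsilyl)diazomethane, C[Si](C)(C)C=[N+]=[N-]
Why: O-methylation of a vinylogous acid by a diazoalkane touches only the acidic enol, and the C7 oxygen is expected to take the methyl group because the enol proton should rest there, hydrogen-bonded to the C6 ester carbonyl, and the methyl group is delivered within the ion pair; C5 and C6 are not affected.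

Step 10
Reactants: 14 methyl (5S,6R)-7,8-dimethoxy-4,9-dioxo-6-(triethylsilyloxy)-2-{4-[tri(propan-2-yl)silyloxy]phenyl}-1-oxaspiro[4.4]nona-2,7-diene-6-carboxylate
Product: 15 methyl (5S,6R)-6-hydroxy-2-(4-hydroxyphenyl)-7,8-dimethoxy-4,9-dioxo-1-oxaspiro[4.4]nona-2,7-diene-6-carboxylate
Conditions: TBAF (3 equiv), AcOH (3 equiv), THF, 0 °C → rt
Reagents that add atoms: none
Why: Fluoride-mediated desilylation removes both silyl ethers, and the acetic acid buffer keeps the medium from becoming basic, which protects the free C6 hydroxy compound from retro-aldol opening and so keeps C5 and C6 intact.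

**Compound list**

1 | 1-(4-hydroxyphenyl)ethan-1-one | CC(=O)c1ccc(O)cc1 | starting material
2 | 1-{4-[tri(propan-2-yl)silyloxy]phenyl}ethan-1-one | CC(=O)c1ccc(O[Si](C(C)C)(C(C)C)C(C)C)cc1 | intermediate
3 | (benzyloxy)acetyl chloride | O=C(Cl)COCc1ccccc1 | starting material
4 | 4-(benzyloxy)-1-{4-[tri(propan-2-yl)silyloxy]phenyl}butane-1,3-dione | O=C(COCc1ccccc1)CC(=O)c1ccc(O[Si](C(C)C)(C(C)C)C(C)C)cc1 | intermediate
5 | 4-hydroxy-1-{4-[tri(propan-2-yl)silyloxy]phenyl}butane-1,3-dione | O=C(CO)CC(=O)c1ccc(O[Si](C(C)C)(C(C)C)C(C)C)cc1 | intermediate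
6 | 5-{4-[tri(propan-2-yl)silyloxy]phenyl}furan-3(2H)-one | O=C1COC(c2ccc(O[Si](C(C)C)(C(C)C)C(C)C)cc2)=C1 | intermediate
7 | methoxyacetyl chloride | COCC(Cl)=O | starting material
8 | 1-(3-hydroxy-5-{4-[tri(propan-2-yl)silyloxy]phenyl}furan-2-yl)-2-methoxyethan-1-one | COCC(=O)c1oc(-c2ccc(O[Si](C(C)C)(C(C)C)C(C)C)cc2)cc1O | intermediate
9 | 2-methoxy-1-(3-(triethylsilyloxy)-5-{4-[tri(propan-2-yl)silyloxy]phenyl}furan-2-yl)ethan-1-one | COCC(=O)c1oc(-c2ccc(O[Si](C(C)C)(C(C)C)C(C)C)cc2)cc1O[Si](CC)(CC)CC | intermediate
10 | dimethyl 2-oxopropanedioate | COC(=O)C(=O)C(=O)OC | starting material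
11 | rac-dimethyl 2-[2-(methoxyacetyl)-3-oxo-5-{4-[tri(propan-2-yl)silyloxy]phenyl}-2,3-dihydrofuran-2-yl]-2-(triethylsilyloxy)propanedioate | COCC(=O)C1(C(O[Si](CC)(CC)CC)(C(=O)OC)C(=O)OC)OC(c2ccc(O[Si](C(C)C)(C(C)C)C(C)C)cc2)=CC1=O | intermediate
12 | dimethyl 2-[(2S)-2-(methoxyacetyl)-3-oxo-5-{4-[tri(propan-2-yl)silyloxy]phenyl}-2,3-dihydrofuran-2-yl]-2-(triethylsilyloxy)propanedioate | COCC(=O)[C@@]1(C(O[Si](CC)(CC)CC)(C(=O)OC)C(=O)OC)OC(c2ccc(O[Si](C(C)C)(C(C)C)C(C)C)cc2)=CC1=O | intermediate
13 | methyl (5S,6R)-7-hydroxy-8-methoxy-4,9-dioxo-6-(triethylsilyloxy)-2-{4-[tri(propan-2-yl)silyloxy]phenyl}-1-oxaspiro[4.4]nona-2,7-diene-6-carboxylate | COC(=O)[C@@]1(O[Si](CC)(CC)CC)C(O)=C(OC)C(=O)[C@]12OC(c1ccc(O[Si](C(C)C)(C(C)C)C(C)C)cc1)=CC2=O | intermediate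
14 | methyl (5S,6R)-7,8-dimethoxy-4,9-dioxo-6-(triethylsilyloxy)-2-{4-[tri(propan-2-yl)silyloxy]phenyl}-1-oxaspiro[4.4]nona-2,7-diene-6-carboxylate | COC(=O)[C@@]1(O[Si](CC)(CC)CC)C(OC)=C(OC)C(=O)[C@]12OC(c1ccc(O[Si](C(C)C)(C(C)C)C(C)C)cc1)=CC2=O | intermediate
15 | methyl (5S,6R)-6-hydroxy-2-(4-hydroxyphenyl)-7,8-dimethoxy-4,9-dioxo-1-oxaspiro[4.4]nona-2,7-diene-6-carboxylate | COC(=O)[C@@]1(O)C(OC)=C(OC)C(=O)[C@]12OC(c1ccc(O)cc1)=CC2=O | target

**Step count and risks**

Total step count: 10. Longest linear sequence: 10 steps (1 → 15).

Steps most likely to fail: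

Step 8 (key step). The closure may discriminate poorly between the two ester groups, or prefer the other one, because the difference between the silyloxy group and the spectator ester next to O1 and C4 is modest. The C8 enolate may also close slowly, since its double bond lies inside the forming five-membered ring. That would leave time for the triethylsilyl group to move from the C6 oxygen to the enolate oxygen, followed by retro-aldol loss of the oxomalonate, or for methoxide to attack C9. The fallback takes the choice between the two carboxyl groups out of the C–C bond-forming step. It sets out from 12: mono-hydrolysis (Me3SnOH, 1,2-dichloroethane, 60 °C, or an esterase at pH 7) should give two diastereomeric half-esters, which are separated. The one with the free carboxyl group in the position that is to become C7, the (2S)-half-ester F1, is kept. Its epimer at the malonate carbon, the (2R)-half-ester F2, is returned to 12 with TMSCHN2. F1 is converted with carbonyldiimidazole (THF, rt) into the acyl imidazolide F3. LiHMDS (THF, −78 °C) then closes the ring by attack of the C8 enolate on the acyl imidazole only, the methyl ester being inert at this temperature, and the sequence comes back to the route at 13. Mono-hydrolysis of a malonate, acyl imidazolide formation and C-acylation of a ketone enolate by an activated acyl group are all known chemistry, and the more electrophilic acyl group also answers a sluggish closure.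

Step 9. Methylation may take place on the C9 enol oxygen, the less crowded of the two, instead of the C7 oxygen next to the silyloxy-bearing C6. The fallback replaces kinetic alkylation of the enol oxygen by reversible, acid-catalysed enol ether formation on the unprotected compound. It sets out from 13: both silyl groups are removed first (TBAF, AcOH, THF) to give the trihydroxy dione F4. Trimethyl orthoformate, MeOH and catalytic camphorsulfonic acid at rt should then convert the vinylogous acid into its methyl enol ether without touching the phenol or the tertiary alcohol. Because the etherification is reversible under these conditions, material methylated on the other enol oxygen is not lost but re-enters the equilibrium when it is returned to the same medium; the position of that equilibrium is not known in advance. The sequence comes back to the route at 15.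

Step 6. The 2-acyl group makes the silyl enol ether a weak donor, so the electrophile may attack the free ring position C3 of the furan instead of C5, or the silyl group may simply be lost before C–C bond formation. The fallback sets out from 8 and 10: direct aldol addition under soft enolisation (MgBr2·OEt2, i-Pr2NEt, CH2Cl2, 0 °C), in which the chelated magnesium diketonate can react only through its central carbon C5, should give the free tertiary alcohol F5. Silylation with TESOTf and 2,6-lutidine (CH2Cl2, −78 → 0 °C) returns to the route at 11.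

**Further compounds**

F1 | step 8 | (2S)-3-methoxy-2-[(2S)-2-(methoxyacetyl)-3-oxo-5-{4-[tri(propan-2-yl)silyloxy]phenyl}-2,3-dihydrofuran-2-yl]-3-oxo-2-(triethylsilyloxy)propanoic acid | COCC(=O)[C@@]1([C@@](O[Si](CC)(CC)CC)(C(=O)OC)C(=O)O)OC(c2ccc(O[Si](C(C)C)(C(C)C)C(C)C)cc2)=CC1=O
F2 | step 8 | (2R)-3-methoxy-2-[(2S)-2-(methoxyacetyl)-3-oxo-5-{4-[tri(propan-2-yl)silyloxy]phenyl}-2,3-dihydrofuran-2-yl]-3-oxo-2-(triethylsilyloxy)propanoic acid | COCC(=O)[C@@]1([C@](O[Si](CC)(CC)CC)(C(=O)OC)C(=O)O)OC(c2ccc(O[Si](C(C)C)(C(C)C)C(C)C)cc2)=CC1=O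
F3 | step 8 | methyl (2S)-3-(1H-imidazol-1-yl)-2-[(2S)-2-(methoxyacetyl)-3-oxo-5-{4-[tri(propan-2-yl)silyloxy]phenyl}-2,3-dihydrofuran-2-yl]-3-oxo-2-(triethylsilyloxy)propanoate | COCC(=O)[C@@]1([C@@](O[Si](CC)(CC)CC)(C(=O)OC)C(=O)n3ccnc3)OC(c2ccc(O[Si](C(C)C)(C(C)C)C(C)C)cc2)=CC1=O
F4 | step 9 | methyl (5S,6R)-6,7-dihydroxy-2-(4-hydroxyphenyl)-8-methoxy-4,9-dioxo-1-oxaspiro[4.4]nona-2,7-diene-6-carboxylate | COC(=O)[C@@]1(O)C(O)=C(OC)C(=O)[C@]12OC(c1ccc(O)cc1)=CC2=O
F5 | step 6 | rac-dimethyl 2-hydroxy-2-[2-(methoxyacetyl)-3-oxo-5-{4-[tri(propan-2-yl)silyloxy]phenyl}-2,3-dihydrofuran-2-yl]propanedioate | COCC(=O)C1(C(O)(C(=O)OC)C(=O)OC)OC(c2ccc(O[Si](C(C)C)(C(C)C)C(C)C)cc2)=CC1=O
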